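# Proposed synthesis of 2,3,4,7-tetrabromoindole (15) by cycloaromatization with bromine-atom capture

## The problem

2,3,4,7-Tetrabromoindole (15) is a flat, achiral pyrrole–benzene bicycle, so there is no stereocenter and the only thing to control is the position of four bromine atoms. The two on the pyrrole ring, at C2 and C3, sit where an N–H indole reacts with electrophiles unaided, C3 first and C2 second. The two on the benzene ring (ring B), at C4 and C7, sit where it does not: once C3 and C2 are filled, electrophilic bromination moves on to C5 and C6. The C4/C7 pair must therefore be bought inside a benzene starting material or written into the reaction that makes ring B. Aryl C–Br bonds do not tolerate organolithium reagents, zerovalent palladium or dissolving metals, and an N–H 2,3-dibromoindole is electron-rich and easily oxidized, so all metal chemistry should be finished before the first bromine arrives and the pyrrole bromines should come last. The enabling feature is that C4 and C7 are para to each other with only C5–H and C6–H between them, which is the pattern a 1,4-didehydrobenzene leaves when each radical centre takes up one atom. If ring B is closed by cycloaromatization of a pyrrole carrying ethynyl groups at its C2 and C3, the two terminal alkyne carbons become C5 and C6 and the radical centres fall on the carbons attached to C7a and C3a, that is on C7 and C4. The synthesis thus reduces to making a 2,3-diethynylpyrrole and making the diradical choose bromine.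

## Retrosynthesis

**15 to 13.** The C2–Br and C3–Br bonds are cut first. These are the only bromines the indole nucleus accepts by its innate reactivity, so removing them costs nothing in selectivity, whereas C4–Br and C7–Br could not be put back at this stage. The precursor, 4,7-dibromoindole 13, carries half the halogen and is a robust compound. The forward reaction must substitute C3 (giving 3,4,7-tribromoindole 14 in the flask), then C2, and stop; the two bromines already on ring B should keep that ring out of play.

**13 to 12.** The N–H bond is traced back to an N–S bond in 4,7-dibromo-1-(4-methylphenylsulfonyl)indole 12. The sulfonyl group is not needed by the target but by everything before it: it directs metalation, tempers the pyrrole toward radicals and stands heat. It is taken off before the last brominations because an N-sulfonylindole is too deactivated for clean substitution at C2. The forward step must cleave a sulfonamide without touching two aryl bromides.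

**12 to 9 and 10 (key disconnection).** Three bonds are cut at once: C5–C6, C4–Br and C7–Br. This leads back through the 4,7-diradical 11 to 2,3-diethynyl-1-(4-methylphenylsulfonyl)pyrrole 9 and two molecules of bromotrichloromethane 10, one for each bromine atom. The neighbouring cuts either open ring B through C3a–C4 and C7–C7a or start from a dibromobenzene and build the pyrrole; they are weighed under "Roads not taken". This cut is preferred because it delivers ring B at the aromatic oxidation level with both halogens placed by the ring-forming event, on carbons that have no hydrogen to lose. The precursor 9 is monocyclic, halogen-free and bears two identical two-carbon side chains. The forward reaction must cyclize at a temperature the substrate tolerates, put bromine and not hydrogen or chlorine on both radical centres, and leave the terminal alkynes untouched by CCl3 radicals until they have cyclized.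

**9 to 8.** The two C(sp)–H bonds are traced back to C(sp)–Si bonds in the bis-silyl compound 8. The alkyne termini must be unsubstituted in 9, since any group there would end up on C5 and C6 and would raise the cyclization barrier. The silyl caps serve only the coupling step and come off immediately before use.

**8 to 5 and 6.** The C2–C(sp) and C3–C(sp) bonds are cut, giving 3-bromo-2-iodo-1-(4-methylphenylsulfonyl)pyrrole 5 and two equivalents of trimethylsilylacetylene 6. Building the alkynes by homologation of aldehydes would require a pyrrole-2,3-dicarbaldehyde, which is harder to reach than the dihalide. The forward reaction is a two-fold cross-coupling in one flask; the iodide reacts first (through the mono-alkyne 7) and the bromide on warming.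

**5 to 3.** The C2–I bond is cut, leading to 3-bromo-1-(4-methylphenylsulfonyl)pyrrole 3 through its 2-lithio derivative 4. Deprotonation is chosen over electrophilic iodination because the sulfonyl group and the bromine both point to C2, whereas an electrophile would not reliably tell C2 from C5. The forward step needs kinetic lithiation and a fast quench.

**3 to 1.** The nitrogen substituent is exchanged, back to 3-bromo-1-(triisopropylsilyl)pyrrole 1. This compound is sold with bromine at C3, a position that direct halogenation of a simple pyrrole does not give cleanly; the bulky silyl group is what put it there. The forward step passes through the unstable 3-bromopyrrole 2, which must be sulfonylated without being stored.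

## Roads not taken

**Alternative 1: vinyl nitrene closure onto a dibromobenzene.** The cut is N1–C7a, made on ethyl 4,7-dibromo-1H-indole-2-carboxylate A1. In the forward direction, thermal denitrogenation of ethyl (Z)-2-azido-3-(2,5-dibromophenyl)acrylate A2 gives a vinyl nitrene, in equilibrium with its 2H-azirine, which bonds to the ortho carbon (Hemetsberger–Knittel synthesis). A2 comes from 2,5-dibromobenzaldehyde A3 and ethyl azidoacetate A4 by Knoevenagel condensation.

- Merits: both ring B bromines are bought in A3. Regiochemistry is not a question, because one ortho position carries bromine and only the other can accept nitrogen. The reaction type is thoroughly established.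
- Weak points: the ester at C2 is a passenger sitting exactly where the target needs bromine. Removing it means saponification to 4,7-dibromo-1H-indole-2-carboxylic acid A5 and a hot decarboxylation beside two aryl bromides before compound 13 is reached. A4 and A2 are energetic azides that have to be heated.
- Comparison: this road is better precedented than the chosen plan and, at about five steps to 15 through 13, shorter. On reliability it is ahead. The chosen plan can set against it only that it needs no azide, no passenger group and no decarboxylation, and that it places the C4/C7 bromines in the ring-forming event instead of inheriting them.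

**Alternative 2: ring B by cycloaddition of a dibromothiophene dioxide.** The cut runs through C3a–C4 and C7–C7a, made on tert-butyl cis-4,7-dibromo-2,3,3a,7a-tetrahydroindole-1-carboxylate A6 (racemic; both stereocenters vanish on aromatization). In the forward direction, 2,5-dibromothiophene 1,1-dioxide A7 reacts as an electron-poor diene with the enecarbamate tert-butyl 2,3-dihydropyrrole-1-carboxylate A8 in a [4+2] cycloaddition, and the bridged adduct extrudes its sulfonyl bridge to leave the cyclohexa-1,3-diene A6.

- Merits: the route is convergent, the symmetrical diene removes any orientation problem, the electronic pairing is sound, and cycloaddition–extrusion of thiophene dioxides is a known reaction type, which the chosen key step is not.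
- Weak points: A6 lies two oxidation levels below an indole. While ring B is being dehydrogenated, 1,5-hydrogen shifts can move hydrogen onto a bromine-bearing carbon and open aromatization by dehydrobromination, which deletes one of the bromines the step was meant to secure. Oxidation to tert-butyl 4,7-dibromoindole-1-carboxylate A9 and carbamate removal are still needed to reach 13. A7 needs a powerful oxygen-transfer oxidant for its preparation and tends to dimerize.
- Comparison: on paper it is a step or two shorter than the chosen plan and its ring-forming event has precedent. The chosen plan sets against it that cycloaromatization gives ring B directly at the aromatic level, with no oxidation-state correction and no elimination pathway.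

**Alternative 3: annulation of a bromine-flanked aryne.** The cuts are N1–C7a and C3–C3a, made on 4,7-dibromo-1-(4-methylphenylsulfonyl)indolin-3-ol A10 (racemic; the carbinol stereocenter disappears on dehydration). In the forward direction, a fluoride source acts on 3,6-dibromo-2-(trimethylsilyl)phenyl trifluoromethanesulfonate A11 to release 3,6-dibromobenzyne A12. The sulfonamide nitrogen of N-(2-oxoethyl)-4-methylbenzenesulfonamide A13 adds to it, and the resulting aryl anion closes onto the tethered aldehyde.

- Merits: the aryne is symmetrical, so only one orientation exists. The conditions are mild (room temperature against roughly 200 °C), and aryne insertion–cyclization is a known reaction type. Acid-catalysed dehydration of A10 lands on compound 12 of the chosen route, so the endgame is shared.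
- Weak points: after nitrogen has added, the negative charge sits on a carbon ortho to bromine, the classical arrangement for expelling bromide and forming a second aryne, so closure onto the aldehyde must outrun β-elimination. A13 is an enolizable α-amino aldehyde with an acidic N–H; it can quench the aryl anion by proton transfer and it self-condenses. A11 requires several steps of metalation chemistry on a dibromophenol, where halogen–metal exchange and halogen migration threaten.
- Comparison: this road is ahead in mildness and in precedent of reaction type, and about equal in step count once A11 has been made. The chosen plan sets against it that its reactive intermediates are σ-radicals, to which a neighbouring bromine is indifferent, and that its precursor 9 is assembled in four routine operations with no carbanion next to bromine.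

Key step: step 5

Remark on the chemistry: commercial Bu4NF solution is taken to contain water, so in step 1 the desilylated pyrrole is present as the N–H compound 2 until base and sulfonyl chloride are added. In compounds 9 to 12, pyrrole C2 and C3 become indole C7a and C3a.

**Step 1**  
Reactants: 1 3-bromo-1-(triisopropylsilyl)pyrrole  
Product: 3 3-bromo-1-(4-methylphenylsulfonyl)pyrrole, via 3-bromopyrrole 2 (not isolated)  
Conditions: Bu4NF (1.0 equiv), THF, 0 °C, 15 min; then powdered NaOH, TsCl, 0 °C to rt, same flask  
Reagents that add atoms: 4-methylbenzenesulfonyl chloride (TsCl), Cc1ccc(cc1)S(Cl)(=O)=O  
Why: Fluoride-induced N-desilylation followed in the same flask by N-sulfonylation under phase-transfer-type conditions, with the Bu4N+ ion already present as the transfer cation; the unstable N–H pyrrole 2 is never concentrated, and the tosyl group is installed because it directs the next lithiation to C2, tolerates the PdCl2(PPh3)2/CuI coupling and heat, and deactivates the pyrrole toward electrophilic radicals.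

**Step 2**  
Reactants: 3 3-bromo-1-(4-methylphenylsulfonyl)pyrrole  
Product: 5 3-bromo-2-iodo-1-(4-methylphenylsulfonyl)pyrrole, via 3-bromo-2-lithio-1-tosylpyrrole 4 (not isolated)  
Conditions: LiN(iPr)2 (1.1 equiv), THF, −78 °C; then I2 in THF, −78 °C  
Reagents that add atoms: iodine, II  
Why: Directed ortho-lithiation: the N-sulfonyl group and the C3 bromine jointly acidify C2–H, so LiN(iPr)2 should give the 2-lithio species 4 as the kinetic product at −78 °C, and iodine, a fast electrophile, traps it before lithium can migrate to C5 by proton transfer or a halogen dance can begin.

**Step 3**  
Reactants: 5 3-bromo-2-iodo-1-(4-methylphenylsulfonyl)pyrrole; 6 trimethylsilylacetylene  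
Product: 8 1-(4-methylphenylsulfonyl)-2,3-bis[(trimethylsilyl)ethynyl]pyrrole, via 3-bromo-1-tosyl-2-[(trimethylsilyl)ethynyl]pyrrole 7 (not isolated)  
Conditions: 6 (4 equiv), PdCl2(PPh3)2 (5 mol %), CuI (10 mol %), Et3N–DMF, rt then 70 °C, sealed tube, argon  
Reagents that add atoms: none  
Why: Two-fold Sonogashira coupling in one flask: the C2–I bond reacts at room temperature to give 7, and warming then engages the C3–Br bond, which the N-sulfonyl group and the adjacent alkyne make electron-poor enough for oxidative addition; the alkyne is used in excess in a closed vessel because it is volatile and partly lost to Glaser homocoupling.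

**Step 4**  
Reactants: 8 1-(4-methylphenylsulfonyl)-2,3-bis[(trimethylsilyl)ethynyl]pyrrole  
Product: 9 2,3-diethynyl-1-(4-methylphenylsulfonyl)pyrrole  
Conditions: K2CO3 (0.2 equiv), MeOH–THF, 0 °C, 30 min; cold work-up, solution of 9 used at once  
Reagents that add atoms: none  
Why: Base-catalysed methanolysis of the two alkynyl C–Si bonds (protodesilylation); with substoichiometric K2CO3 at 0 °C the N–S bond should stay intact, and 9 is kept cold in solution and carried on at once because terminal enediynes oligomerize on storage.

**Step 5**  
Reactants: 9 2,3-diethynyl-1-(4-methylphenylsulfonyl)pyrrole; 10 bromotrichloromethane  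
Product: 12 4,7-dibromo-1-(4-methylphenylsulfonyl)indole, via 1-tosylindole-4,7-diyl diradical 11 (not isolated)  
Conditions: degassed 10 as solvent and bromine source (large excess, two molecules consumed per molecule of 9; 9 at about 0.002 M), silica-lined steel flow coil under back-pressure, about 210 °C, residence time of minutes, dark  
Reagents that add atoms: bromotrichloromethane (second molecule of 10), BrC(Cl)(Cl)Cl  
Why: Proposed new method: thermal Bergman cycloaromatization of the hex-3-ene-1,5-diyne unit of 9, whose ene is the pyrrole C2=C3 bond, joins the two terminal alkyne carbons (the future C5 and C6) and leaves the singlet σ,σ-diradical 11 with its radical centres at the future C4 and C7; each centre then abstracts a bromine atom from the C–Br bond of a separate molecule of the solvent 10, so that two molecules of 10 are consumed for each molecule of 9, and the two CCl3 radicals released end as hexachloroethane. The closest known reaction type is the Bergman cycloaromatization of acyclic and arene-fused enediynes in tetrahalomethane solvents, which gives 1,4-dihaloarenes by halogen-atom abstraction; a pyrrole-fused enediyne and bromine delivery to C4/C7 of an indole have no such precedent. Ring B is closed in a formal 6-endo-dig mode (C1–C6 bonding of the enediyne), and no stereocenter is formed. Because the five-membered ring splays the alkynes further apart than a benzene ring does, a higher temperature than for 1,2-diethynylbenzene is expected, although the N-sulfonyl group flanking the C2 alkyne should press it toward its partner. The selectivity needed is chemoselectivity: bromine must win over hydrogen, over chlorine and over unimolecular escape of the C7 radical onto the neighbouring tosyl ring, which is secured by using the weak C–Br bond of 10 as neat solvent (about 10 M), so that atom transfer also outruns reopening of 11. Radical-chain Kharasch addition of 10 to unreacted terminal alkyne is held back by high dilution of 9, exclusion of oxygen and a short residence time, and the N-tosyl group makes both the pyrrole ring and the conjugated alkynes poorer partners for the electrophilic CCl3 radical.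

**Step 6**  
Reactants: 12 4,7-dibromo-1-(4-methylphenylsulfonyl)indole  
Product: 13 4,7-dibromoindole  
Conditions: KOH, MeOH–THF, 60 °C  
Reagents that add atoms: none  
Why: Nucleophilic cleavage of the sulfonamide N–S bond by hydroxide/methoxide, the indolide being a good leaving group and the strain between the tosyl group and the adjacent C7 bromine adding driving force; unactivated aryl bromides are inert to these conditions.

**Step 7**  
Reactants: 13 4,7-dibromoindole  
Product: 15 2,3,4,7-tetrabromoindole, via 3,4,7-tribromoindole 14 (not isolated)  
Conditions: NBS (2.1 equiv), anhydrous THF, 0 °C to rt, dark  
Reagents that add atoms: N-bromosuccinimide (NBS), O=C1CCC(=O)N1Br  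
Why: Electrophilic aromatic substitution with an N-bromoimide: C3, the most nucleophilic position of an N–H indole, is brominated first to give 14, and the second equivalent then substitutes C2, the only activated position left; ring B already bears two deactivating bromines, so the reaction should stop at four.

## Compound list

```
1 | 3-bromo-1-(triisopropylsilyl)pyrrole | CC(C)[Si](C(C)C)(C(C)C)n1ccc(Br)c1 | starting material
2 | 3-bromopyrrole | Brc1cc[nH]c1 | intermediate
3 | 3-bromo-1-(4-methylphenylsulfonyl)pyrrole | Cc1ccc(cc1)S(=O)(=O)n1ccc(Br)c1 | intermediate
4 | [3-bromo-1-(4-methylphenylsulfonyl)pyrrol-2-yl]lithium | [Li]c1c(Br)ccn1S(=O)(=O)c1ccc(C)cc1 | intermediate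
5 | 3-bromo-2-iodo-1-(4-methylphenylsulfonyl)pyrrole | Cc1ccc(cc1)S(=O)(=O)n1ccc(Br)c1I | intermediate
6 | trimethylsilylacetylene | C#C[Si](C)(C)C | starting material
7 | 3-bromo-1-(4-methylphenylsulfonyl)-2-[(trimethylsilyl)ethynyl]pyrrole | Cc1ccc(cc1)S(=O)(=O)n1ccc(Br)c1C#C[Si](C)(C)C | intermediate
8 | 1-(4-methylphenylsulfonyl)-2,3-bis[(trimethylsilyl)ethynyl]pyrrole | Cc1ccc(cc1)S(=O)(=O)n1ccc(C#C[Si](C)(C)C)c1C#C[Si](C)(C)C | intermediate
9 | 2,3-diethynyl-1-(4-methylphenylsulfonyl)pyrrole | Cc1ccc(cc1)S(=O)(=O)n1ccc(C#C)c1C#C | intermediate
10 | bromotrichloromethane | BrC(Cl)(Cl)Cl | starting material
11 | 1-(4-methylphenylsulfonyl)indole-4,7-diyl (singlet sigma,sigma-diradical) | Cc1ccc(cc1)S(=O)(=O)n1ccc2[c]cc[c]c12 | intermediate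
12 | 4,7-dibromo-1-(4-methylphenylsulfonyl)indole | Cc1ccc(cc1)S(=O)(=O)n1ccc2c(Br)ccc(Br)c12 | intermediate
13 | 4,7-dibromoindole | Brc1ccc(Br)c2[nH]ccc12 | intermediate
14 | 3,4,7-tribromoindole | Brc1c[nH]c2c(Br)ccc(Br)c12 | intermediate
15 | 2,3,4,7-tetrabromoindole | Brc1[nH]c2c(Br)ccc(Br)c2c1Br | target
```

Total step count: 7. Longest linear sequence: 7 steps (1 to 15).

## Steps least certain to work

**Step 5 (key step, labelled as a proposed new method).** The most likely failure is a radical chain that consumes the diyne before it cyclizes. Every bromine transfer to 11 releases a CCl3 radical, and its addition to a terminal alkyne of 9, followed by bromine transfer from 10, is a self-propagating Kharasch addition. Behind this stand thermal oligomerization of 9 if the barrier is higher than estimated, and incomplete bromine capture: hydrogen transfer, or ipso attack of the C7 radical on the tosyl ring five atoms away with loss of the sulfonyl group. The fallback uses known chemistry and gives up making ring B. Purchased 1,4-dibromo-2-nitrobenzene F1 is treated with three equivalents of vinylmagnesium bromide in THF at −40 °C (Bartoli indole synthesis). The ortho bromine supplies the steric push this reaction needs, the [3,3] shift can only go to the single hydrogen-bearing ortho carbon, and the product is 13. This fallback sets out from no numbered compound of the route but from purchased F1. It replaces steps 1 to 6 (compounds 1 to 12) and comes back to the route at 13, from which step 7 runs unchanged.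

**Step 3.** Oxidative addition into the C3–Br bond of 7 may stall, because the pyrrole is still comparatively electron-rich and the site is flanked by the new alkyne, while 6 is drained by CuI-mediated homocoupling. The fallback changes the electrophile instead of forcing the catalyst. The coupling is run at room temperature only and 7 is isolated. Bromine–lithium exchange with t-BuLi (2 equiv) in THF at −78 °C and a quench with I2 should give 3-iodo-1-(4-methylphenylsulfonyl)-2-[(trimethylsilyl)ethynyl]pyrrole F2, whose C–I bond should couple with 6 at room temperature under the same PdCl2(PPh3)2/CuI system. The fallback sets out from 7 and comes back at 8.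

**Step 4.** Methoxide may attack sulfur as well as silicon, so that the tosyl group is lost together with the silyl caps, and the base can set off oligomerization of the terminal diyne. The fallback avoids silyl caps and base altogether. Two-fold Stille coupling of 5 with tributyl(ethynyl)stannane [Pd(PPh3)4, toluene, 60 then 90 °C] introduces the free ethynyl groups directly under neutral conditions, by way of 3-bromo-2-ethynyl-1-(4-methylphenylsulfonyl)pyrrole F3, which reacts on in the flask. The fallback sets out from 5 and comes back at 9, replacing steps 3 and 4.

**Step 7.** The free N–H indole may be over-oxidized by the N-bromoimide in the presence of traces of water, or the second substitution may stop short because C2 of 14 is deactivated by three bromines. The fallback brominates with the tosyl group still on and uses a carbanion for C2. Compound 12 is brominated at C3 with Br2 in CH2Cl2 to give 3,4,7-tribromo-1-(4-methylphenylsulfonyl)indole F4. LiN(iPr)2 at −78 °C then removes the C2 proton, now flanked by the sulfonyl group and the C3 bromine, and 1,2-dibromotetrachloroethane delivers bromine to give 2,3,4,7-tetrabromo-1-(4-methylphenylsulfonyl)indole F5. KOH in MeOH–THF finally removes the tosyl group. The fallback sets out from 12 and comes back at 15, replacing steps 6 and 7.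

## Further compounds

```
F1 | step 5 | 1,4-dibromo-2-nitrobenzene | O=[N+]([O-])c1cc(Br)ccc1Br
F2 | step 3 | 3-iodo-1-(4-methylphenylsulfonyl)-2-[(trimethylsilyl)ethynyl]pyrrole | Cc1ccc(cc1)S(=O)(=O)n1ccc(I)c1C#C[Si](C)(C)C
F3 | step 4 | 3-bromo-2-ethynyl-1-(4-methylphenylsulfonyl)pyrrole | Cc1ccc(cc1)S(=O)(=O)n1ccc(Br)c1C#C
F4 | step 7 | 3,4,7-tribromo-1-(4-methylphenylsulfonyl)indole | Cc1ccc(cc1)S(=O)(=O)n1cc(Br)c2c(Br)ccc(Br)c12
F5 | step 7 | 2,3,4,7-tetrabromo-1-(4-methylphenylsulfonyl)indole | Cc1ccc(cc1)S(=O)(=O)n1c(Br)c(Br)c2c(Br)ccc(Br)c12
A1 | alternative 1 | ethyl 4,7-dibromo-1H-indole-2-carboxylate | CCOC(=O)c1cc2c(Br)ccc(Br)c2[nH]1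
A2 | alternative 1 | ethyl (Z)-2-azido-3-(2,5-dibromophenyl)acrylate | CCOC(=O)/C(N=[N+]=[N-])=C/c1cc(Br)ccc1Br
A3 | alternative 1 | 2,5-dibromobenzaldehyde | O=Cc1cc(Br)ccc1Br
A4 | alternative 1 | ethyl azidoacetate | CCOC(=O)CN=[N+]=[N-]
A5 | alternative 1 | 4,7-dibromo-1H-indole-2-carboxylic acid | OC(=O)c1cc2c(Br)ccc(Br)c2[nH]1
A6 | alternative 2 | tert-butyl cis-4,7-dibromo-2,3,3a,7a-tetrahydroindole-1-carboxylate (racemic, one enantiomer drawn) | CC(C)(C)OC(=O)N1CC[C@@H]2C(Br)=CC=C(Br)[C@H]12
A7 | alternative 2 | 2,5-dibromothiophene 1,1-dioxide | O=S1(=O)C(Br)=CC=C1Br
A8 | alternative 2 | tert-butyl 2,3-dihydropyrrole-1-carboxylate | CC(C)(C)OC(=O)N1CCC=C1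
A9 | alternative 2 | tert-butyl 4,7-dibromoindole-1-carboxylate | CC(C)(C)OC(=O)n1ccc2c(Br)ccc(Br)c12
A10 | alternative 3 | 4,7-dibromo-1-(4-methylphenylsulfonyl)indolin-3-ol (racemic, one enantiomer drawn) | Cc1ccc(cc1)S(=O)(=O)N1C[C@@H](O)c2c(Br)ccc(Br)c12
A11 | alternative 3 | 3,6-dibromo-2-(trimethylsilyl)phenyl trifluoromethanesulfonate | C[Si](C)(C)c1c(Br)ccc(Br)c1OS(=O)(=O)C(F)(F)F
A12 | alternative 3 | 3,6-dibromobenzyne | BrC1=CC=C(Br)C#C1
A13 | alternative 3 | N-(2-oxoethyl)-4-methylbenzenesulfonamide | Cc1ccc(cc1)S(=O)(=O)NCC=O
```
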